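**Retrosynthetic overview**
- The target comes from a butenolide enal by 1,2-reduction of the aldehyde and desilylation.
- Key disconnection: the C5–CH2 bond and the lactone C–O bond are made together by an asymmetric vinylogous Mukaiyama aldol/lactonisation between a C20 silyl dienol ether (west half) and a C5 (Z)-formylacrylate (east half). This one step sets the (S) centre, fixes the (E)-trisubstituted olefin that carries the future CH2OH, joins the halves and closes the butenolide.
- The formylacrylate comes from furan-3-ylmethanol by regioselective singlet-oxygen oxidation; all butenolide carbons come from the furan.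
- The dienol ether comes from an α-alkylated crotonaldehyde, made by B-alkyl Suzuki coupling of 2-bromocrotonaldehyde with a homoallyl borane. The borane comes from dihydro-β-ionone by ketone-to-alkyne conversion and zirconium-catalysed methylalumination/vinylation.
- Ring order: the cyclohexene ring is bought; the butenolide is the only ring built, and it is closed in the fragment-coupling step.

Assumption: the target is the (5S) butenolide with both chain olefins E, as the SMILES defines; dihydro-β-ionone, crotonaldehyde and furan-3-ylmethanol are commercial.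

**Route**

Step 1
Reactants: 1 4-(2,6,6-trimethylcyclohex-1-en-1-yl)butan-2-one (dihydro-β-ionone)
Product: 3 2-(but-3-yn-1-yl)-1,3,3-trimethylcyclohex-1-ene, via enol phosphate 2 (not isolated)
Conditions: LiN(iPr)2 (1.05 equiv), THF, −78 °C; ClP(O)(OEt)2, −78 °C → rt; then LiN(iPr)2 (2.3 equiv), THF, −78 °C → rt; H2O
Reagents that add atoms: none
Why: Negishi methyl-ketone-to-alkyne conversion, in which kinetic deprotonation at the methyl group, O-phosphorylation and base-induced β-elimination of the enol phosphate give the terminal alkyne while the tetrasubstituted ring olefin is untouched.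

Step 2
Reactants: 3 2-(but-3-yn-1-yl)-1,3,3-trimethylcyclohex-1-ene
Product: 5 2-[(3E)-3-methylhexa-3,5-dien-1-yl]-1,3,3-trimethylcyclohex-1-ene, via alkenyldimethylalane 4 (not isolated)
Conditions: Me3Al (2 equiv), Cp2ZrCl2 (0.25 equiv), CH2Cl2, 0 °C → rt; evaporate; vinyl bromide, Pd(PPh3)4 (5 mol %), ZnCl2 (20 mol %), THF, rt
Reagents that add atoms: trimethylaluminium C[Al](C)C; vinyl bromide C=CBr
Why: Negishi zirconium-catalysed syn-methylalumination places CH3 on the internal and Al on the terminal alkyne carbon, and the alkenylalane is cross-coupled in the same flask with vinyl bromide with retention, which fixes the (E)-trisubstituted olefin.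

Step 3
Reactants: 6 (2E)-but-2-enal (crotonaldehyde)
Product: 8 (2Z)-2-bromobut-2-enal, via anti dibromide 7 (not isolated)
Conditions: Br2, CH2Cl2, 0 °C; then Et3N, 0 °C → rt
Reagents that add atoms: bromine BrBr
Why: Bromine addition followed by amine-induced dehydrobromination (E1cB through the enolate) gives the thermodynamically preferred (Z)-α-bromoenal, whose geometry is erased again in step 5.

Step 4
Reactants: 5 2-[(3E)-3-methylhexa-3,5-dien-1-yl]-1,3,3-trimethylcyclohex-1-ene; 8 (2Z)-2-bromobut-2-enal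
Product: 10 (2E)-2-[(3E)-4-methyl-6-(2,6,6-trimethylcyclohex-1-en-1-yl)hex-3-en-1-yl]but-2-enal, via alkyl-9-BBN 9 (not isolated)
Conditions: 9-BBN (1.05 equiv), THF, 0 °C → rt; then 8 (1.2 equiv), Pd(dppf)Cl2 (5 mol %), AsPh3 (5 mol %), Cs2CO3 (2 equiv), DMF/H2O, rt
Reagents that add atoms: none
Why: 9-BBN hydroborates only the terminal vinyl CH2 of the diene (anti-Markovnikov, hindered olefins untouched) and the B-alkyl Suzuki–Miyaura coupling proceeds with retention at the sp2 carbon, placing the whole west chain on the α-carbon of the crotonaldehyde unit.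

Step 5
Reactants: 10 (2E)-2-[(3E)-4-methyl-6-(2,6,6-trimethylcyclohex-1-en-1-yl)hex-3-en-1-yl]but-2-enal
Product: 11 tert-butyl(dimethyl)({(1E)-2-[(3E)-4-methyl-6-(2,6,6-trimethylcyclohex-1-en-1-yl)hex-3-en-1-yl]buta-1,3-dien-1-yl}oxy)silane
Conditions: TBSOTf (1.3 equiv), Et3N (2 equiv), CH2Cl2, 0 °C → rt; Et3N-deactivated silica
Reagents that add atoms: tert-butyldimethylsilyl trifluoromethanesulfonate CC(C)(C)[Si](C)(C)OS(=O)(=O)C(F)(F)F
Why: Soft enolisation (γ-deprotonation of the O-silylated enal by the amine) gives the 1-silyloxydiene, and only the γ-CH3 can be deprotonated because the α-CH2 of the chain is cross-conjugated.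

Step 6
Reactants: 12 furan-3-ylmethanol
Product: 13 tert-butyl(furan-3-ylmethoxy)dimethylsilane
Conditions: TBSCl, imidazole, DMF, rt
Reagents that add atoms: tert-butyldimethylsilyl chloride CC(C)(C)[Si](C)(C)Cl
Why: Standard O-silylation of a primary alcohol, needed so that no free OH binds the boron promoter in step 9.

Step 7
Reactants: 13 tert-butyl(furan-3-ylmethoxy)dimethylsilane
Product: 15 4-({[tert-butyl(dimethyl)silyl]oxy}methyl)-5-hydroxyfuran-2(5H)-one, via furan endoperoxide 14 (not isolated)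
Conditions: O2, hν (visible), tetraphenylporphyrin (cat.), iPr2NEt (1.5 equiv), CH2Cl2, −78 °C → rt
Reagents that add atoms: dioxygen O=O
Why: [4+2] cycloaddition of singlet oxygen gives the endoperoxide, and the hindered amine removes the less hindered bridgehead hydrogen (Kornblum–DeLaMare fragmentation), so the carbonyl forms remote from the substituent and the lactol carbon next to it.

Step 8
Reactants: 15 4-({[tert-butyl(dimethyl)silyl]oxy}methyl)-5-hydroxyfuran-2(5H)-one
Product: 16 methyl (2Z)-3-({[tert-butyl(dimethyl)silyl]oxy}methyl)-4-oxobut-2-enoate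
Conditions: KHCO3 (1.2 equiv), MeI (3 equiv), DMF, 0 °C, dark; used at once
Reagents that add atoms: iodomethane CI
Why: The lactol is the ring tautomer of the (Z)-formylacrylic acid, so bicarbonate opens it to the carboxylate and SN2 O-methylation traps the open-chain aldehyde ester with the Z geometry inherited from the ring.

Step 9
Reactants: 11 tert-butyl(dimethyl)({(1E)-2-[(3E)-4-methyl-6-(2,6,6-trimethylcyclohex-1-en-1-yl)hex-3-en-1-yl]buta-1,3-dien-1-yl}oxy)silane; 16 methyl (2Z)-3-({[tert-butyl(dimethyl)silyl]oxy}methyl)-4-oxobut-2-enoate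
Product: 18 (2E,5E)-2-{2-[(2S)-3-({[tert-butyl(dimethyl)silyl]oxy}methyl)-5-oxo-2,5-dihydrofuran-2-yl]ethylidene}-6-methyl-8-(2,6,6-trimethylcyclohex-1-en-1-yl)oct-5-enal, via hydroxy ester 17 (not isolated)
Conditions: N-Ts-D-tryptophan (1.0 equiv), PhBCl2 (1.0 equiv), CH2Cl2, rt, evaporate; then 16 (1.3 equiv), 11 (1.0 equiv), iPrOH (1.1 equiv), EtCN, −78 °C; aq. NaHCO3; PPTS (cat.), CH2Cl2, rt
Reagents that add atoms: none
Why: Oxazaborolidinone-promoted asymmetric vinylogous Mukaiyama aldol, in which the terminal CH2 of the dienol ether attacks the boron-bound aldehyde through an open transition state to give the (E)-enal; the indole of the D-tryptophan-derived promoter is expected (Corey model) to shield the Re face so that Si-face attack gives the (S) carbinol, which then lactonises onto the cis ester to close the butenolide.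

Step 10
Reactants: 18 (2E,5E)-2-{2-[(2S)-3-({[tert-butyl(dimethyl)silyl]oxy}methyl)-5-oxo-2,5-dihydrofuran-2-yl]ethylidene}-6-methyl-8-(2,6,6-trimethylcyclohex-1-en-1-yl)oct-5-enal
Product: 19 (5S)-4-({[tert-butyl(dimethyl)silyl]oxy}methyl)-5-[(2E,6E)-3-(hydroxymethyl)-7-methyl-9-(2,6,6-trimethylcyclohex-1-en-1-yl)nona-2,6-dien-1-yl]furan-2(5H)-one
Conditions: NaBH4 (1.0 equiv), CeCl3·7H2O (1.2 equiv), MeOH, −78 °C; aq. NH4Cl
Reagents that add atoms: none
Why: Luche 1,2-reduction takes the aldehyde far faster than the butenolide at −78 °C, creates no stereocentre and leaves the olefin geometry (CH2OH trans to the CH2 on C5) and C5 intact.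

Step 11
Reactants: 19 (5S)-4-({[tert-butyl(dimethyl)silyl]oxy}methyl)-5-[(2E,6E)-3-(hydroxymethyl)-7-methyl-9-(2,6,6-trimethylcyclohex-1-en-1-yl)nona-2,6-dien-1-yl]furan-2(5H)-one
Product: 20 (5S)-4-(hydroxymethyl)-5-[(2E,6E)-3-(hydroxymethyl)-7-methyl-9-(2,6,6-trimethylcyclohex-1-en-1-yl)nona-2,6-dien-1-yl]furan-2(5H)-one
Conditions: HF·pyridine, pyridine/THF, 0 °C → rt
Reagents that add atoms: none
Why: Fluoride-mediated desilylation of the primary TBS ether under buffered, non-basic conditions, so the base-sensitive C5–H is not epimerised and the lactone and olefins survive.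

**Compound list**
1 | 4-(2,6,6-trimethylcyclohex-1-en-1-yl)butan-2-one (dihydro-β-ionone) | CC(=O)CCC1=C(C)CCCC1(C)C | starting material
2 | diethyl 4-(2,6,6-trimethylcyclohex-1-en-1-yl)but-1-en-2-yl phosphate | C=C(CCC1=C(C)CCCC1(C)C)OP(=O)(OCC)OCC | intermediate
3 | 2-(but-3-yn-1-yl)-1,3,3-trimethylcyclohex-1-ene | C#CCCC1=C(C)CCCC1(C)C | intermediate
4 | dimethyl[(1E)-2-methyl-4-(2,6,6-trimethylcyclohex-1-en-1-yl)but-1-en-1-yl]alumane | C[Al](C)/C=C(\C)CCC1=C(C)CCCC1(C)C | intermediate
5 | 2-[(3E)-3-methylhexa-3,5-dien-1-yl]-1,3,3-trimethylcyclohex-1-ene | C=C/C=C(\C)CCC1=C(C)CCCC1(C)C | intermediate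
6 | (2E)-but-2-enal | C/C=C/C=O | starting material
7 | (2R*,3S*)-2,3-dibromobutanal (racemic, one enantiomer drawn) | C[C@@H](Br)[C@@H](Br)C=O | intermediate
8 | (2Z)-2-bromobut-2-enal | C/C=C(\Br)C=O | intermediate
9 | 9-[(3E)-4-methyl-6-(2,6,6-trimethylcyclohex-1-en-1-yl)hex-3-en-1-yl]-9-borabicyclo[3.3.1]nonane | B1(CC/C=C(\C)CCC2=C(C)CCCC2(C)C)C2CCCC1CCC2 | intermediate
10 | (2E)-2-[(3E)-4-methyl-6-(2,6,6-trimethylcyclohex-1-en-1-yl)hex-3-en-1-yl]but-2-enal | C/C=C(/C=O)CC/C=C(\C)CCC1=C(C)CCCC1(C)C | intermediate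
11 | tert-butyl(dimethyl)({(1E)-2-[(3E)-4-methyl-6-(2,6,6-trimethylcyclohex-1-en-1-yl)hex-3-en-1-yl]buta-1,3-dien-1-yl}oxy)silane | C=C/C(CC/C=C(\C)CCC1=C(C)CCCC1(C)C)=C/O[Si](C)(C)C(C)(C)C | intermediate
12 | furan-3-ylmethanol | OCc1ccoc1 | starting material
13 | tert-butyl(furan-3-ylmethoxy)dimethylsilane | CC(C)(C)[Si](C)(C)OCc1ccoc1 | intermediate
14 | 5-({[tert-butyl(dimethyl)silyl]oxy}methyl)-2,3,7-trioxabicyclo[2.2.1]hept-5-ene (racemic) | CC(C)(C)[Si](C)(C)OCC1=CC2OOC1O2 | intermediate
15 | 4-({[tert-butyl(dimethyl)silyl]oxy}methyl)-5-hydroxyfuran-2(5H)-one (racemic lactol) | CC(C)(C)[Si](C)(C)OCC1=CC(=O)OC1O | intermediate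
16 | methyl (2Z)-3-({[tert-butyl(dimethyl)silyl]oxy}methyl)-4-oxobut-2-enoate | COC(=O)/C=C(\C=O)CO[Si](C)(C)C(C)(C)C | intermediate
17 | methyl (2Z,4S,6E,10E)-3-({[tert-butyl(dimethyl)silyl]oxy}methyl)-7-formyl-4-hydroxy-11-methyl-13-(2,6,6-trimethylcyclohex-1-en-1-yl)trideca-2,6,10-trienoate | COC(=O)/C=C(CO[Si](C)(C)C(C)(C)C)\[C@@H](O)C/C=C(/C=O)CC/C=C(\C)CCC1=C(C)CCCC1(C)C | intermediate
18 | (2E,5E)-2-{2-[(2S)-3-({[tert-butyl(dimethyl)silyl]oxy}methyl)-5-oxo-2,5-dihydrofuran-2-yl]ethylidene}-6-methyl-8-(2,6,6-trimethylcyclohex-1-en-1-yl)oct-5-enal | CC(C)(C)[Si](C)(C)OCC1=CC(=O)O[C@H]1C/C=C(/C=O)CC/C=C(\C)CCC1=C(C)CCCC1(C)C | intermediate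
19 | (5S)-4-({[tert-butyl(dimethyl)silyl]oxy}methyl)-5-[(2E,6E)-3-(hydroxymethyl)-7-methyl-9-(2,6,6-trimethylcyclohex-1-en-1-yl)nona-2,6-dien-1-yl]furan-2(5H)-one | CC(C)(C)[Si](C)(C)OCC1=CC(=O)O[C@H]1C/C=C(/CO)CC/C=C(\C)CCC1=C(C)CCCC1(C)C | intermediate
20 | (5S)-4-(hydroxymethyl)-5-[(2E,6E)-3-(hydroxymethyl)-7-methyl-9-(2,6,6-trimethylcyclohex-1-en-1-yl)nona-2,6-dien-1-yl]furan-2(5H)-one (CNP0313405.3) | CC1=C(CC/C(C)=C/CC/C(=C\C[C@@H]2OC(=O)C=C2CO)CO)C(C)(C)CCC1 | target

**Step count and risk**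
Total steps: 11. Longest linear sequence: 7 steps (steps 1, 2, 4, 5, 9, 10, 11 from dihydro-β-ionone).

Most likely to fail, first: step 9. The promoter has not been used on a γ-oxo-enoate aldehyde, so enantioselectivity, 1,2- versus 1,4-addition and the facial sense are all unproven. The fallback makes the stereocentre and the enal olefin in two separate reagent-controlled operations. It sets out from aldehyde ester 16 and alkylborane 9 and comes back at 18. Aldehyde 16 is allylated with (−)-Ipc2B(allyl) (from (+)-α-pinene; Et2O, −78 °C; NaBO3·4H2O work-up). This reagent adds to the Si face of aldehydes, as in the Brown allylation of benzaldehyde to the (S) carbinol. The resulting methyl (2Z,4S)-3-({[tert-butyl(dimethyl)silyl]oxy}methyl)-4-hydroxyhepta-2,6-dienoate F1 lactonises on work-up to (5S)-4-({[tert-butyl(dimethyl)silyl]oxy}methyl)-5-(prop-2-en-1-yl)furan-2(5H)-one F2. In parallel, borane 9 is coupled with 2-bromoprop-2-enal under the conditions of step 4 to give (5E)-6-methyl-2-methylidene-8-(2,6,6-trimethylcyclohex-1-en-1-yl)oct-5-enal F3. Cross-metathesis of F2 with F3 (second-generation Hoveyda–Grubbs catalyst, CH2Cl2, 40 °C) then gives 18. This pairing of a terminal olefin with a 2-substituted acrolein is known to give (E)-trisubstituted enals, and the hindered chain and ring olefins stay out of the metathesis.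

Second: step 4. The α-bromoenal may not tolerate the basic aqueous coupling, or the borane may add to it in a conjugate sense. The fallback replaces the sp2–sp3 coupling by enolate-type alkylation. It sets out from diene 5 (with crotonaldehyde 6 for the nucleophile) and comes back at 10. Diene 5 is hydroborated as before to 9 and oxidised (NaOH, H2O2) to (3E)-4-methyl-6-(2,6,6-trimethylcyclohex-1-en-1-yl)hex-3-en-1-ol F4. This is converted (I2, PPh3, imidazole) into 2-[(3E)-6-iodo-3-methylhex-3-en-1-yl]-1,3,3-trimethylcyclohex-1-ene F5. Crotonaldehyde 6 is condensed with cyclohexylamine to (1E,2E)-N-cyclohexylbut-2-en-1-imine F6. Its azadienyl anion (LiN(iPr)2, THF/DMPU, −78 °C) is alkylated at the α-carbon by F5 to give N-cyclohexyl-2-ethenyl-6-methyl-8-(2,6,6-trimethylcyclohex-1-en-1-yl)oct-5-en-1-imine F7. Aqueous oxalic acid hydrolyses F7 and moves the olefin into conjugation to give 10. The unconjugated aldehyde would be silylated to the same dienol ether 11 in step 5, so incomplete isomerisation does no harm.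

Third: step 8. The open-chain (Z)-aldehyde ester may isomerise to E or close to the pseudo-ester. The fallback avoids compounds 15 and 16 and builds the butenolide by ring-closing metathesis instead. It sets out from dienol ether 11 and comes back at 18. Commercial 2-methylidenepropane-1,3-diol is monosilylated (NaH, TBSCl, THF) to 2-({[tert-butyl(dimethyl)silyl]oxy}methyl)prop-2-en-1-ol F8 and oxidised (MnO2, CH2Cl2) to 2-({[tert-butyl(dimethyl)silyl]oxy}methyl)prop-2-enal F9. The vinylogous aldol of 11 with F9 under the promoter of step 9 (same facial argument, same priority order) gives (2E,5E)-2-[(3S)-4-({[tert-butyl(dimethyl)silyl]oxy}methyl)-3-hydroxypent-4-en-1-ylidene]-6-methyl-8-(2,6,6-trimethylcyclohex-1-en-1-yl)oct-5-enal F10. Acylation (acryloyl chloride, iPr2NEt, CH2Cl2, −78 °C) gives (3S,5E,9E)-2-({[tert-butyl(dimethyl)silyl]oxy}methyl)-6-formyl-10-methyl-12-(2,6,6-trimethylcyclohex-1-en-1-yl)dodeca-1,5,9-trien-3-yl prop-2-enoate F11. Ring-closing metathesis of the acrylate onto the 1,1-disubstituted olefin (second-generation Hoveyda–Grubbs catalyst, toluene, 80 °C) closes the butenolide to 18. The conjugated enal olefin is deactivated and should not compete for the six-membered lactone.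

**Further compounds**
F1 | step 9 | methyl (2Z,4S)-3-({[tert-butyl(dimethyl)silyl]oxy}methyl)-4-hydroxyhepta-2,6-dienoate | COC(=O)/C=C(CO[Si](C)(C)C(C)(C)C)\[C@@H](O)CC=C
F2 | step 9 | (5S)-4-({[tert-butyl(dimethyl)silyl]oxy}methyl)-5-(prop-2-en-1-yl)furan-2(5H)-one | CC(C)(C)[Si](C)(C)OCC1=CC(=O)O[C@H]1CC=C
F3 | step 9 | (5E)-6-methyl-2-methylidene-8-(2,6,6-trimethylcyclohex-1-en-1-yl)oct-5-enal | C=C(C=O)CC/C=C(\C)CCC1=C(C)CCCC1(C)C
F4 | step 4 | (3E)-4-methyl-6-(2,6,6-trimethylcyclohex-1-en-1-yl)hex-3-en-1-ol | OCC/C=C(\C)CCC1=C(C)CCCC1(C)C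
F5 | step 4 | 2-[(3E)-6-iodo-3-methylhex-3-en-1-yl]-1,3,3-trimethylcyclohex-1-ene | ICC/C=C(\C)CCC1=C(C)CCCC1(C)C
F6 | step 4 | (1E,2E)-N-cyclohexylbut-2-en-1-imine | C/C=C/C=N/C1CCCCC1
F7 | step 4 | N-cyclohexyl-2-ethenyl-6-methyl-8-(2,6,6-trimethylcyclohex-1-en-1-yl)oct-5-en-1-imine (racemic, 5E) | C=CC(C=NC1CCCCC1)CC/C=C(\C)CCC1=C(C)CCCC1(C)C
F8 | step 8 | 2-({[tert-butyl(dimethyl)silyl]oxy}methyl)prop-2-en-1-ol | C=C(CO)CO[Si](C)(C)C(C)(C)C
F9 | step 8 | 2-({[tert-butyl(dimethyl)silyl]oxy}methyl)prop-2-enal | C=C(C=O)CO[Si](C)(C)C(C)(C)C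
F10 | step 8 | (2E,5E)-2-[(3S)-4-({[tert-butyl(dimethyl)silyl]oxy}methyl)-3-hydroxypent-4-en-1-ylidene]-6-methyl-8-(2,6,6-trimethylcyclohex-1-en-1-yl)oct-5-enal | C=C(CO[Si](C)(C)C(C)(C)C)[C@@H](O)C/C=C(/C=O)CC/C=C(\C)CCC1=C(C)CCCC1(C)C
F11 | step 8 | (3S,5E,9E)-2-({[tert-butyl(dimethyl)silyl]oxy}methyl)-6-formyl-10-methyl-12-(2,6,6-trimethylcyclohex-1-en-1-yl)dodeca-1,5,9-trien-3-yl prop-2-enoate | C=CC(=O)O[C@H](C(=C)CO[Si](C)(C)C(C)(C)C)C/C=C(/C=O)CC/C=C(\C)CCC1=C(C)CCCC1(C)C
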